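**The stall.** Read the stall in blue before you fit anything. Blue's X stands at 21% after 40.0 min and 19% after 60.0 min. L is the limiting reagent, and one L per X, my assumption since L was never read, would allow 35.0%. X stops short of that, so I suspect that Q is being lost.

| setting | amber | blue | flask |
|---|---|---|---|
| G | 0.18 M | 0.18 M | 0.18 M |
| L | 0.126 M | 0.063 M | 0.126 M |
| Q | 0.90 mM | 0.90 mM | 0.90 mM |
| remark | the very flask that is asked about, followed so far | run made earlier |  |

| run | time / min | X / % | G / % |
|---|---|---|---|
| amber | 1.33 | 3 | 99 |
| amber | 2.50 | 5 | 93 |
| amber | 4.00 | 7 | 92 |
| amber | 5.00 | 10 | 90 |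
| amber | 6.00 | 9 | 87 |
| blue | 5.00 | 4 | 93 |
| blue | 15.0 | 11 | 86 |
| blue | 25.0 | 17 | 82 |
| blue | 40.0 | 21 | 75 |
| blue | 60.0 | 19 | 81 |

(standard deviation of a reading: 2 percentage points)

- apparent order in Q when 10% of the G are converted (percent change of the rate of making X for one percent more Q charged)
- apparent order in L when 10% of the G are converted (percent change of the rate of making X for one percent more L charged)

- the numbers in the tables scatter by 2 percentage points (one standard deviation)
- no earlier run changes the charge of Q; that part of a forecast is a guess

**First way.** Compare average rates up to the mark of 10%. Amber shows X 10% after 5.00 min, blue 11% after 15.0 min. Halving [L] thus reads as an order of 1.45, give or take 0.390.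

**Second way.** This reckoning is mine: take the rate as following [G][L][Q]. At the mark, amber's [L] has fallen, so one percent more L charged raises [L] by 1.17 percent. Blue's early rate over its stall gives a loss constant of 0.0349 min⁻¹, which reads high, since the fall in [L] is counted in it too. The toll, 0.175, is that constant times the time to the mark, the share of Q lost on the way. More L arrives sooner and saves about that share, so the order in L is 1.34. The order in Q, one plus the toll, is 1.18, a reckoning that no run tests. The two ways differ by 0.110, less than the scatter, though they share one blue reading.

**The forecast.** It gave 1 for Q and 1.05 for L, saying “halving L cuts the rate by a factor of about 2.3”. My figure for L stands higher.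

**The flask.** The order in L is 1.3 and the order in Q 1.1.

    G + L + Q → Q + X (k = 3.70 M⁻² s⁻¹)
    Q → Z (k = 4.30 × 10⁻⁴ s⁻¹)

By 8.00 min the flask holds Q at 81.4% and Z at 18.6% of the catalyst charged. With 0.026 min⁻¹ for the step from Q to Z, the toll on the flask's way to the mark at 4.81 min is 0.125, lower than my 0.175, and in blue, up to its reading of 11% after 15.0 min, it is 0.390.

The data come from a simulation for substances that don't exist, noise included.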